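## Plan

1. Retrosynthesis cuts, in this order: the C6′ carbinol / C3′ ketone pair (back to a C6′ ketone and a C3′ silyl ether), then the C13–C1′ bond (an oxygen-to-carbon 1,3-shift, back to a C13 spiroketal carrying a C6′=C1′ enol ether), then the two C13–O ketal bonds. This separates a tricyclic C13 ketone from a cyclohexene cis-diol.
2. Enabling feature: spiro carbon C13 of ring C bears an ether oxygen bound to C5′ and a C–C bond to C1′, and C6′ between them bears OH. The ring C13–O–C5′–C6′–C1′ (ring D) is therefore an oxolan-3-ol, the reduced form of the oxolan-3-one obtained when the C13–O6′ bond of a ketal of the cis-C5′,C6′ diol is exchanged for C13–C1′.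
3. Forward, tricycle: rings A and B by enantioselective polyene cyclisation onto an anisole (latent ring C), Birch reduction to the ring C enone, C8 methyl by a radical delivered from the C6 oxygen.
4. Forward, upper unit: chain by aldol and allylboration, ring E by ring-closing metathesis; then ketalisation, allyl-to-enol ether shift, rearrangement (closes ring D) and redox adjustment.
5. Stereochemistry: C10/C5 from the chiral acid, C6 from hydride on the face away from the axial methyls, C9 thermodynamic, C8 from the tether. C3′/C4′ come from the aldol auxiliary, C5′/C6′ from the pinene-derived borane, C13 and C1′ from the rearrangement, and the C6′ carbinol from hydride anti to the C5′–O bond.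

Key step: step 20

Remark on numbering: terpenoid numbers C1–C14 for the tricycle (rings A, B, C; methyls on C4, C4, C8, C10); primed numbers C1′–C6′ for the carbocycle of the upper unit (ring E; C3′ ketone carbon, C4′ methyl carbon); ring D is the oxolane.
Assumption: the facial senses of the chiral proton source (step 2) and of the pinene-derived borane (step 16) are taken from the usual behaviour of these reagent families. The spiroketals are expected as C13 epimer mixtures, which does not matter because C13 becomes planar in the key step.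

## Route

Step 1
Reactants: 1 3-methoxybenzylmagnesium chloride; 2 geranyl bromide [(2E)-1-bromo-3,7-dimethylocta-2,6-diene]
Product: 3 1-[(3E)-4,8-dimethylnona-3,7-dien-1-yl]-3-methoxybenzene
Conditions: Li2CuCl4 (3 mol %), THF, −10 °C
Reagents that add atoms: none
Why: Copper-catalysed sp3–sp3 coupling of a benzylic Grignard reagent with a primary allylic bromide (Kochi-type) should occur at the α-carbon with retention of the E alkene, giving the homogeranyl arene that holds C1–C10 and the future ring C.

Step 2
Reactants: 3 1-[(3E)-4,8-dimethylnona-3,7-dien-1-yl]-3-methoxybenzene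
Product: 4 (5R,10R)-13-methoxypodocarpa-8,11,13-triene
Conditions: (S)-2-(2-fluorobenzyloxy)-2′-hydroxy-1,1′-binaphthyl·SnCl4 (1.1 equiv), toluene, −78 °C; then CF3CO2H, SnCl4, i-PrNO2, −78 °C
Reagents that add atoms: none
Why: Enantioselective cationic polyene cyclisation in which the Lewis acid-assisted chiral Brønsted acid protonates the terminal alkene, the chain folds chair–chair and the arene closes ring B para to the methoxy group, so that C10 and C5 arise trans; the (S) ligand is chosen as the mirror image of the one associated with the 10β-methyl series, the achiral acid completes cyclisation of monocyclic material, and the enantiomeric purity can be raised by crystallisation at ketone 5.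

Step 3
Reactants: 4 (5R,10R)-13-methoxypodocarpa-8,11,13-triene
Product: 5 (5R,10R)-13-methoxypodocarpa-8,11,13-trien-7-one
Conditions: CrO3, AcOH–H2O, rt
Reagents that add atoms: chromium trioxide, O=[Cr](=O)=O
Why: Benzylic oxidation at C7, the only benzylic methylene (C10 is quaternary), is a standard reaction of podocarpatrienes and gives the aryl ketone that opens the way to C6.

Step 4
Reactants: 5 (5R,10R)-13-methoxypodocarpa-8,11,13-trien-7-one
Product: 7 (5R,10R)-13-methoxypodocarpa-6,8,11,13-tetraene, via benzylic alcohol 6 (not isolated)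
Conditions: NaBH4, MeOH, 0 °C; then TsOH (cat.), benzene, 80 °C
Reagents that add atoms: none
Why: Hydride reduction followed by acid-catalysed dehydration through the benzylic cation should give the C6=C7 styrene, whichever C7 epimer of the alcohol forms.

Step 5
Reactants: 7 (5R,10R)-13-methoxypodocarpa-6,8,11,13-tetraene
Product: 9 (5R,10R)-13-methoxypodocarpa-8,11,13-trien-6-one, via 6,7-epoxide 8 (not isolated)
Conditions: mCPBA, NaHCO3, CH2Cl2, 0 °C; then ZnI2 (cat.), benzene, rt
Reagents that add atoms: 3-chloroperoxybenzoic acid, OOC(=O)c1cccc(Cl)c1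
Why: Prilezhaev epoxidation on the face away from the axial C4 and C10 methyls and Meinwald rearrangement (benzylic C7–O cleavage, 1,2-hydride shift from C6) is the classical dihydronaphthalene-to-2-tetralone route and moves the oxygen to C6.

Step 6
Reactants: 9 (5R,10R)-13-methoxypodocarpa-8,11,13-trien-6-one
Product: 10 (5R,6S,10R)-13-methoxypodocarpa-8,11,13-trien-6-ol
Conditions: NaBH4, MeOH, −20 °C
Reagents that add atoms: none
Why: Hydride reduction of the hindered C6 ketone should occur from the face opposite the syn-axial C4 and C10 methyls, which sets C6 with the hydroxyl axial on the methyl face, as the target requires.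

Step 7
Reactants: 10 (5R,6S,10R)-13-methoxypodocarpa-8,11,13-trien-6-ol
Product: 12 (5R,6S,9R,10S)-6-hydroxypodocarp-8(14)-en-13-one, via dihydroanisole 11 (not isolated)
Conditions: Li, NH3(l), THF, t-BuOH, −33 °C; then 2 M HCl, MeOH, rt
Reagents that add atoms: water, O
Why: Birch reduction of the anisole to the 1-methoxy-1,4-diene, then acid hydrolysis and conjugation, is the 19-nor-steroid sequence; it gives the ring C enone and sets C9 by thermodynamic protonation, H9 anti to the C10 methyl.

Step 8
Reactants: 12 (5R,6S,9R,10S)-6-hydroxypodocarp-8(14)-en-13-one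
Product: 13 (bromomethyl)dimethylsilyl ether of 12
Conditions: BrCH2SiMe2Cl, imidazole, DMF, rt
Reagents that add atoms: (bromomethyl)chlorodimethylsilane, C[Si](C)(Cl)CBr
Why: Silylation of the axial C6 hydroxyl with a small, reactive chlorosilane installs the radical precursor on the oxygen that lies syn-axial to the position where the C8 methyl is needed.

Step 9
Reactants: 13 (bromomethyl)dimethylsilyl ether of 12
Product: 14 cyclic siloxane (O6–SiMe2–CH2–C8 bridge) of podocarpan-13-one
Conditions: Bu3SnH (slow addition), AIBN (cat.), benzene, 80 °C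
Reagents that add atoms: none
Why: Silicon-tethered radical cyclisation, a 6-exo-trig addition of the nucleophilic α-silyl radical to the β-carbon C8 of the enone, delivers the carbon from the C6 oxygen and so sets C8 on the face of the C10 methyl with a trans B/C fusion; the α-keto radical at C14 is then reduced by the stannane.

Step 10
Reactants: 14 cyclic siloxane (O6–SiMe2–CH2–C8 bridge) of podocarpan-13-one
Product: 15 (5R,6S,8R,9R,10S)-6-hydroxy-8-methylpodocarpan-13-one
Conditions: Bu4NF, DMF, 70 °C
Reagents that add atoms: none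
Why: Fluoride-induced protodesilylation of the cyclic siloxane turns the Si–CH2 group into the C8 methyl and frees the C6 hydroxyl, completing the reductive-methylation sequence without touching the stereocentres.

Step 11
Reactants: 15 (5R,6S,8R,9R,10S)-6-hydroxy-8-methylpodocarpan-13-one
Product: 16 (5R,6S,8R,9R,10S)-8-methyl-13-oxopodocarpan-6-yl acetate
Conditions: Ac2O, Sc(OTf)3 (cat.), MeCN, −20 °C
Reagents that add atoms: acetic anhydride, CC(=O)OC(C)=O
Why: Lewis acid-catalysed acylation with a mixed anhydride/acylium donor is the method used for very hindered (even tertiary) alcohols and should acetylate the C6 hydroxyl, which is flanked by three syn-axial methyls, at a temperature at which the ketone is inert.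

Step 12
Reactants: 17 (S)-4-benzyl-3-propionyl-1,3-oxazolidin-2-one; 18 acrolein
Product: 19 (S)-4-benzyl-3-[(2S,3R)-3-hydroxy-2-methylpent-4-enoyl]-1,3-oxazolidin-2-one
Conditions: Bu2BOTf, i-Pr2NEt, CH2Cl2, −78 → 0 °C; then pH 7 buffer, MeOH, H2O2
Reagents that add atoms: none
Why: Evans syn aldol reaction through the Z boron enolate and a chair transition state, in which the (S) auxiliary sets the C4′ methyl and the C3′ oxygen syn with the required absolute sense.

Step 13
Reactants: 19 (S)-4-benzyl-3-[(2S,3R)-3-hydroxy-2-methylpent-4-enoyl]-1,3-oxazolidin-2-one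
Product: 20 (S)-4-benzyl-3-[(2S,3R)-3-(tert-butyldimethylsilyloxy)-2-methylpent-4-enoyl]-1,3-oxazolidin-2-one
Conditions: TBSOTf, 2,6-lutidine, CH2Cl2, −78 °C
Reagents that add atoms: tert-butyldimethylsilyl trifluoromethanesulfonate, CC(C)(C)[Si](C)(C)OS(=O)(=O)C(F)(F)F
Why: Silylation of the aldol hydroxyl blocks retro-aldol cleavage and provides the C3′ protecting group that must survive the Lewis acid of the key step.

Step 14
Reactants: 20 (S)-4-benzyl-3-[(2S,3R)-3-(tert-butyldimethylsilyloxy)-2-methylpent-4-enoyl]-1,3-oxazolidin-2-one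
Product: 21 (2R,3R)-3-(tert-butyldimethylsilyloxy)-2-methylpent-4-en-1-ol
Conditions: LiBH4, MeOH (1 equiv), THF, 0 °C
Reagents that add atoms: none
Why: Reductive cleavage of the N-acyl oxazolidinone gives the primary alcohol and returns the auxiliary without epimerising the α-centre.

Step 15
Reactants: 21 (2R,3R)-3-(tert-butyldimethylsilyloxy)-2-methylpent-4-en-1-ol
Product: 22 (2S,3R)-3-(tert-butyldimethylsilyloxy)-2-methylpent-4-enal
Conditions: Dess–Martin periodinane, NaHCO3, CH2Cl2, 0 °C
Reagents that add atoms: none
Why: Dess–Martin oxidation under buffered conditions gives the α-methyl aldehyde without epimerisation or β-elimination; it is used at once.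

Step 16
Reactants: 22 (2S,3R)-3-(tert-butyldimethylsilyloxy)-2-methylpent-4-enal
Product: 24 (3R,4S,5R,6R)-6-(tert-butyldimethylsilyloxy)-5-methylocta-1,7-diene-3,4-diol, via allylboration adduct 23 (not isolated)
Conditions: (+)-Ipc2BH [from (−)-α-pinene], pinacol allenylboronate, Et2O, 0 °C; then 22, −78 °C; then NaOH, H2O2, 0 °C → rt
Reagents that add atoms: allenylboronic acid pinacol ester, C=C=CB1OC(C)(C)C(C)(C)O1; hydrogen peroxide, OO
Why: Hydroboration of the allenylboronate gives an (E)-γ-borylallylborane whose chair-like allylboration makes the two new centres anti, the pinene ligands directing addition to the Re face of the aldehyde against its modest Felkin preference (reagent control), and oxidation of the C–B bond with retention gives the erythro C5′,C6′ diol.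

Step 17
Reactants: 24 (3R,4S,5R,6R)-6-(tert-butyldimethylsilyloxy)-5-methylocta-1,7-diene-3,4-diol
Product: 25 (1R,2S,3R,4R)-4-(tert-butyldimethylsilyloxy)-3-methylcyclohex-5-ene-1,2-diol
Conditions: second-generation Grubbs catalyst (H2IMes)(PCy3)Cl2Ru=CHPh (3 mol %), CH2Cl2, 40 °C
Reagents that add atoms: none
Why: Ring-closing metathesis of a 1,7-diene to a cyclohexene tolerates free allylic hydroxyls (the conduritol precedent) and closes ring E with the C1′=C2′ alkene next to C6′.

Step 18
Reactants: 16 (5R,6S,8R,9R,10S)-8-methyl-13-oxopodocarpan-6-yl acetate; 25 (1R,2S,3R,4R)-4-(tert-butyldimethylsilyloxy)-3-methylcyclohex-5-ene-1,2-diol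
Product: 26 C13 spiroketal (dioxolane on O5′ and O6′) with C1′=C2′ alkene and C3′ silyl ether
Conditions: PPTS (cat.), benzene, reflux, Dean–Stark trap
Reagents that add atoms: none
Why: Acid-catalysed ketalisation of the only ketone with the cis-diol, with azeotropic removal of water, joins the two halves through oxygen; no C–C bond to the β-quaternary ring C ketone has to be made intermolecularly, and any minor enantiomer of 16 is removed here as a diastereomer.

Step 19
Reactants: 26 C13 spiroketal (dioxolane on O5′ and O6′) with C1′=C2′ alkene and C3′ silyl ether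
Product: 27 C13 spiroketal with C6′=C1′ enol ether (4-alkylidene-1,3-dioxolane)
Conditions: [Ir(cod)(PMePh2)2]PF6 (5 mol %, activated with H2, then degassed), THF, rt
Reagents that add atoms: none
Why: Iridium hydride-catalysed allyl-to-enol ether isomerisation is a suprafacial 1,3-hydrogen shift on the open face of ring E (the face away from the dioxolane and its spiro substituent), and that face carries H6′ but not H3′, so the double bond should move toward oxygen O6′ and not toward the silyl ether.

Step 20
Reactants: 27 C13 spiroketal with C6′=C1′ enol ether (4-alkylidene-1,3-dioxolane)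
Product: 28 pentacyclic C6′ ketone (oxolan-3-one, C13–C1′ bond) with C3′ silyl ether
Conditions: Me3SiOTf (1.2 equiv), 2,6-di-tert-butyl-4-methylpyridine, CH2Cl2, −78 → −40 °C; aq. NaHCO3
Reagents that add atoms: none
Why: Me3SiOTf silylates the enol-ether oxygen O6′ and breaks the C13–O6′ bond, the only ketal bond whose oxygen leaves as an enol, giving a C13 oxocarbenium ion still held through O5′ to the C6′ silyl enol ether; the enol carbon C1′ then adds to C13 and loss of the silyl group returns the C6′ ketone, which is a Petasis–Ferrier rearrangement of a 4-alkylidene-1,3-dioxolane to an oxolan-3-one (in effect an intramolecular Mukaiyama-type addition to an oxocarbenium ion). Ring D (C13, O, C5′, C6′, C1′) closes in the 5-(enolendo)-endo-trig mode, formally unfavourable but the mode this rearrangement class follows, and because C1′ and C5′ are 1,3-related on ring E the same event creates the 6-oxabicyclo[3.2.1]octane. C1′ can only bond on the face of ring E that carries O5′, so its configuration is dictated by C5′. C13 is set by the face of the planar oxocarbenium ion that is attacked: the axial face is shielded by the syn-axial C8 methyl, so C1′ should enter equatorially and leave the ring oxygen axial, as in the target, and both ketal epimers of 27 converge on the same cation. The step needs recombination at carbon rather than at oxygen and survival of the acetate and the silyl ether, which low temperature, a hindered pyridine base and a non-nucleophilic counter-ion should secure.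

Step 21
Reactants: 28 pentacyclic C6′ ketone (oxolan-3-one, C13–C1′ bond) with C3′ silyl ether
Product: 29 pentacyclic C6′ ketone with free C3′ hydroxyl
Conditions: HF·pyridine, THF, 0 °C → rt
Reagents that add atoms: none
Why: Fluoride-mediated cleavage of the secondary silyl ether under weakly acidic conditions leaves the hindered acetate, the bridging ketone and the ether untouched.

Step 22
Reactants: 29 pentacyclic C6′ ketone with free C3′ hydroxyl
Product: 30 pentacyclic C3′,C6′ diketone
Conditions: Dess–Martin periodinane, NaHCO3, CH2Cl2, rt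
Reagents that add atoms: none
Why: Dess–Martin oxidation installs the C3′ ketone under neutral conditions, so the β-alkoxy ketone is not exposed to base and the C4′ methyl keeps its equatorial, thermodynamically preferred orientation.

Step 23
Reactants: 30 pentacyclic C3′,C6′ diketone
Product: 31 CNP0188572.2 (target)
Conditions: NaBH4 (0.3 equiv), MeOH–CH2Cl2, −78 °C
Reagents that add atoms: none
Why: Chemoselective hydride reduction of the more electrophilic carbonyl: C6′ is α-alkoxy, angle-strained on the one-carbon bridge and cannot enolise, whereas C3′ is an α-branched cyclohexanone; hydride should enter anti to the C5′–O bond (Felkin–Anh polar control) from the side of the C2′–C3′–C4′ bridge, away from the ring C methylene on C13, and so place the hydroxyl syn to the O–C13 bridge.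

## Compound list

1 | 3-methoxybenzylmagnesium chloride | COc1cccc(C[Mg]Cl)c1 | starting material
2 | geranyl bromide | CC(C)=CCC/C(C)=C/CBr | starting material
3 | 1-[(3E)-4,8-dimethylnona-3,7-dien-1-yl]-3-methoxybenzene | COc1cccc(CC/C=C(\C)CCC=C(C)C)c1 | intermediate
4 | (5R,10R)-13-methoxypodocarpa-8,11,13-triene | C1Cc2cc(OC)ccc2[C@]2(C)CCCC(C)(C)[C@@H]12 | intermediate
5 | (5R,10R)-13-methoxypodocarpa-8,11,13-trien-7-one | C1C(=O)c2cc(OC)ccc2[C@]2(C)CCCC(C)(C)[C@@H]12 | intermediate
6 | (5R,10R)-13-methoxypodocarpa-8,11,13-trien-7-ol (either C7 epimer) | C1C(O)c2cc(OC)ccc2[C@]2(C)CCCC(C)(C)[C@@H]12 | intermediate (not isolated)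
7 | (5R,10R)-13-methoxypodocarpa-6,8,11,13-tetraene | C1=Cc2cc(OC)ccc2[C@]2(C)CCCC(C)(C)[C@@H]12 | intermediate
8 | 6,7-epoxide of 7, oxygen anti to the C10 methyl | [C@@H]12O[C@@H]1c1cc(OC)ccc1[C@]1(C)CCCC(C)(C)[C@@H]21 | intermediate (not isolated)
9 | (5R,10R)-13-methoxypodocarpa-8,11,13-trien-6-one | O=C1Cc2cc(OC)ccc2[C@]2(C)CCCC(C)(C)[C@@H]12 | intermediate
10 | (5R,6S,10R)-13-methoxypodocarpa-8,11,13-trien-6-ol (OH axial, syn to the C10 methyl) | O[C@H]1Cc2cc(OC)ccc2[C@]2(C)CCCC(C)(C)[C@@H]12 | intermediate
11 | (5R,6S,10R)-13-methoxypodocarpa-8,12-dien-6-ol | O[C@H]1CC2=C(CC=C(OC)C2)[C@]2(C)CCCC(C)(C)[C@@H]12 | intermediate (not isolated)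
12 | (5R,6S,9R,10S)-6-hydroxypodocarp-8(14)-en-13-one | O[C@H]1CC2=CC(=O)CC[C@H]2[C@]2(C)CCCC(C)(C)[C@@H]12 | intermediate
13 | 6-O-[(bromomethyl)dimethylsilyl] ether of 12 | BrC[Si](C)(C)O[C@H]1CC2=CC(=O)CC[C@H]2[C@]2(C)CCCC(C)(C)[C@@H]12 | intermediate
14 | cyclic siloxane: O6–SiMe2–CH2–C8 bridge on the C10-methyl face, podocarpan-13-one | C[Si]3(C)O[C@H]1C[C@]2(C3)CC(=O)CC[C@H]2[C@]2(C)CCCC(C)(C)[C@@H]12 | intermediate
15 | (5R,6S,8R,9R,10S)-6-hydroxy-8-methylpodocarpan-13-one | O[C@H]1C[C@]2(C)CC(=O)CC[C@H]2[C@]2(C)CCCC(C)(C)[C@@H]12 | intermediate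
16 | (5R,6S,8R,9R,10S)-8-methyl-13-oxopodocarpan-6-yl acetate | CC(=O)O[C@H]1C[C@]2(C)CC(=O)CC[C@H]2[C@]2(C)CCCC(C)(C)[C@@H]12 | intermediate
17 | (S)-4-benzyl-3-propionyl-1,3-oxazolidin-2-one | CCC(=O)N1[C@@H](Cc2ccccc2)COC1=O | starting material
18 | acrolein | C=CC=O | starting material
19 | (S)-4-benzyl-3-[(2S,3R)-3-hydroxy-2-methylpent-4-enoyl]-1,3-oxazolidin-2-one | C=C[C@@H](O)[C@H](C)C(=O)N1[C@@H](Cc2ccccc2)COC1=O | intermediate
20 | (S)-4-benzyl-3-[(2S,3R)-3-(tert-butyldimethylsilyloxy)-2-methylpent-4-enoyl]-1,3-oxazolidin-2-one | C=C[C@@H](O[Si](C)(C)C(C)(C)C)[C@H](C)C(=O)N1[C@@H](Cc2ccccc2)COC1=O | intermediate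
21 | (2R,3R)-3-(tert-butyldimethylsilyloxy)-2-methylpent-4-en-1-ol | C=C[C@@H](O[Si](C)(C)C(C)(C)C)[C@H](C)CO | intermediate
22 | (2S,3R)-3-(tert-butyldimethylsilyloxy)-2-methylpent-4-enal | C=C[C@@H](O[Si](C)(C)C(C)(C)C)[C@H](C)C=O | intermediate
23 | allylboration adduct: C5′ O-diisopinocampheylborinate, C6′ pinacol boronate | O(B([C@H]1C[C@H]2C[C@@H]([C@@H]1C)C2(C)C)[C@H]1C[C@H]2C[C@@H]([C@@H]1C)C2(C)C)[C@H]([C@H](B1OC(C)(C)C(C)(C)O1)C=C)[C@@H](C)[C@H](O[Si](C)(C)C(C)(C)C)C=C | intermediate (not isolated)
24 | (3R,4S,5R,6R)-6-(tert-butyldimethylsilyloxy)-5-methylocta-1,7-diene-3,4-diol | O[C@H]([C@H](O)C=C)[C@@H](C)[C@H](O[Si](C)(C)C(C)(C)C)C=C | intermediate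
25 | (1R,2S,3R,4R)-4-(tert-butyldimethylsilyloxy)-3-methylcyclohex-5-ene-1,2-diol | O[C@@H]1[C@H](O)C=C[C@@H](O[Si](C)(C)C(C)(C)C)[C@@H]1C | intermediate
26 | C13 spiroketal of 16 with 25 (dioxolane on O5′/O6′, C1′=C2′ alkene, C3′ OTBS; one C13 epimer drawn) | CC(=O)O[C@H]1C[C@]2(C)C[C@]3(CC[C@H]2[C@]2(C)CCCC(C)(C)[C@@H]12)O[C@@H]1[C@H](O3)C=C[C@@H](O[Si](C)(C)C(C)(C)C)[C@@H]1C | intermediate
27 | C13 spiroketal with C6′=C1′ enol ether (one C13 epimer drawn) | CC(=O)O[C@H]1C[C@]2(C)C[C@]3(CC[C@H]2[C@]2(C)CCCC(C)(C)[C@@H]12)O[C@@H]1C(O3)=CC[C@@H](O[Si](C)(C)C(C)(C)C)[C@@H]1C | intermediate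
28 | pentacyclic C6′ ketone with C13–C1′ bond, ring oxygen axial on C13, C3′ OTBS | CC(=O)O[C@H]1C[C@]2(C)C[C@]3(CC[C@H]2[C@]2(C)CCCC(C)(C)[C@@H]12)O[C@@H]1C(=O)[C@H]3C[C@@H](O[Si](C)(C)C(C)(C)C)[C@@H]1C | intermediate
29 | pentacyclic C6′ ketone, C3′ alcohol | CC(=O)O[C@H]1C[C@]2(C)C[C@]3(CC[C@H]2[C@]2(C)CCCC(C)(C)[C@@H]12)O[C@@H]1C(=O)[C@H]3C[C@@H](O)[C@@H]1C | intermediate
30 | pentacyclic C3′,C6′ diketone | CC(=O)O[C@H]1C[C@]2(C)C[C@]3(CC[C@H]2[C@]2(C)CCCC(C)(C)[C@@H]12)O[C@@H]1C(=O)[C@H]3CC(=O)[C@@H]1C | intermediate
31 | CNP0188572.2 | CC(=O)O[C@H]1C[C@]2(C)C[C@]3(CC[C@H]2[C@]2(C)CCCC(C)(C)[C@@H]12)O[C@@H]1[C@H](O)[C@H]3CC(=O)[C@@H]1C | target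

## Step count

Total: 23 steps. Longest linear sequence: 17 steps (steps 1–11, then 18–23); the diol branch (steps 12–17) joins at step 18.

## Steps most likely to fail

**Step 20 (rearrangement).** The tethered oxocarbenium ion and enol silane may separate by proton loss or hydrolysis instead of closing at carbon, because the closure is the strained 5-endo mode onto a fully substituted carbon; attack on the wrong face would give the C13 epimer.
Fallback: carbon first, oxygen second, without a ring constraint on the C–C bond formation. It sets out from 27 and rejoins at 28. Aqueous oxalic acid in THF hydrolyses 27 to ketone 16 and (2S,3R,4R)-4-(tert-butyldimethylsilyloxy)-2-hydroxy-3-methylcyclohexan-1-one F1. The dianion of F1 (LiN(i-Pr)2, 2.1 equiv; alkoxide plus kinetic C1′ enolate), transmetallated with CeCl3, adds to 16 to give the tertiary aldol F2. CSA in benzene then ionises the tertiary C13 hydroxyl, in part through the C13=C1′ alkylidene ketone F3, and the C5′ hydroxyl captures C13. This etherification is reversible and should settle C13 (ring oxygen axial, C1′ equatorial) and C1′ under thermodynamic control.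

**Step 19 (isomerisation).** The iridium hydride may not engage the hindered ring alkene, or may move the double bond toward C3′ (silyl enol ether, loss of silanol).
Fallback: the enol is made regiospecifically on the fragment and the spiroketal is bypassed. It sets out from 25 and 16 and rejoins at 28. MnO2 oxidises the allylic C6′ hydroxyl of 25 to (4R,5R,6S)-4-(tert-butyldimethylsilyloxy)-6-hydroxy-5-methylcyclohex-2-en-1-one F4. Conjugate reduction with LiBH(s-Bu)3 and trapping with Me3SiCl gives the C6′=C1′ enol silane, also O-silylated at C5′, F5. Condensation of F5 with 16 under catalytic Me3SiOTf (CH2Cl2, −78 °C) forms the O5′-bound oxocarbenium ion from the silyl ether and the ketone, and the enol silane closes onto it to give 28.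

**Step 23 (final reduction).** Hydride may also reduce the C3′ ketone, or may be delivered from the O–C13 bridge side and give the C6′ epimer.
Fallback: the order of the redox events is inverted so that no second ketone is present during reduction. It sets out from 28 and rejoins at 31. NaBH4 reduces the C6′ ketone of 28 to the C6′ alcohol with the C3′ silyl ether intact, F6. HF·pyridine gives the C3′,C6′ diol F7. A hindered oxoammonium oxidant (TEMPO, PhI(OAc)2) should then oxidise only the C3′ cyclohexanol, because the bridge carbinol is flanked by two bridgeheads and its ketone is angle-strained.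

## Further compounds

F1 | step 20 | (2S,3R,4R)-4-(tert-butyldimethylsilyloxy)-2-hydroxy-3-methylcyclohexan-1-one | O[C@@H]1C(=O)CC[C@@H](O[Si](C)(C)C(C)(C)C)[C@@H]1C
F2 | step 20 | tertiary aldol of F1 (C1′) with 16 (C13), C13 and C1′ epimers | CC(=O)O[C@H]1C[C@]2(C)CC(O)(CC[C@H]2[C@]2(C)CCCC(C)(C)[C@@H]12)C1C(=O)[C@@H](O)[C@@H](C)[C@H](O[Si](C)(C)C(C)(C)C)C1
F3 | step 20 | C13=C1′ alkylidene ketone (either alkene geometry) | CC(=O)O[C@H]1C[C@]2(C)CC(CC[C@H]2[C@]2(C)CCCC(C)(C)[C@@H]12)=C1C(=O)[C@@H](O)[C@@H](C)[C@H](O[Si](C)(C)C(C)(C)C)C1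
F4 | step 19 | (4R,5R,6S)-4-(tert-butyldimethylsilyloxy)-6-hydroxy-5-methylcyclohex-2-en-1-one | O[C@@H]1C(=O)C=C[C@@H](O[Si](C)(C)C(C)(C)C)[C@@H]1C
F5 | step 19 | 4-(tert-butyldimethylsilyloxy)-5-methyl-1,6-bis(trimethylsilyloxy)cyclohex-1-ene, stereocentres as in F4 | C[Si](C)(C)O[C@@H]1C(O[Si](C)(C)C)=CC[C@@H](O[Si](C)(C)C(C)(C)C)[C@@H]1C
F6 | step 23 | pentacyclic C6′ alcohol with C3′ silyl ether | CC(=O)O[C@H]1C[C@]2(C)C[C@]3(CC[C@H]2[C@]2(C)CCCC(C)(C)[C@@H]12)O[C@@H]1[C@H](O)[C@H]3C[C@@H](O[Si](C)(C)C(C)(C)C)[C@@H]1C
F7 | step 23 | pentacyclic C3′,C6′ diol | CC(=O)O[C@H]1C[C@]2(C)C[C@]3(CC[C@H]2[C@]2(C)CCCC(C)(C)[C@@H]12)O[C@@H]1[C@H](O)[C@H]3C[C@@H](O)[C@@H]1C
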